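Assumption: germacrane numbering is used throughout (ring C1–C10, C14 = CH3 on C10, C15 = CH2OH carbon on C4, C11–C13 = lactone carbons); the target is 3R,6R,7R,8R,10S,4Z, and the catalyst and auxiliary enantiomers are those that give the configurations shown.

## Retrosynthetic overview

1. Niveusin B ⇐ unmasking of the α-methylene lactone (Me3N elimination) ⇐ C15 installed on the enone form of the hemiketal by α-hydroxymethylation.
2. trans-γ-Lactone and 4Z-alkene ⇐ iodolactonisation / dehydroiodination of a C7 acetamide across a 5Z-alkene; 8-angelate ⇐ C8 ketone.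
3. C7 side chain ⇐ RAMP-hydrazone alkylation of a bridged keto-ketal.
4. Oxygen bridge (C3 ketal, C10 quaternary ether) ⇐ enantioselective transannular ketalisation of an achiral cyclodecadienedione.
5. Ten-membered ring ⇐ Birch reduction of 2-methylnaphthalene, then ozonolysis of the ring-fusion alkene. Ring order: carbocycle → bridging THF ketal → γ-lactone.

## Route

**Step 1**
Reactants: 1, 2-methylnaphthalene
Product: 2, 2-methyl-1,4,5,8-tetrahydronaphthalene
Conditions: Na, liq. NH3, EtOH, Et2O, −78 → −33 °C
Reagents that add atoms: none
Why: Birch reduction 1,4-reduces each ring while the alkyl-bearing carbons (C–CH3 and both ring-fusion carbons) stay sp2, giving the isotetralin with a tetrasubstituted central alkene; no stereocentre.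

**Step 2**
Reactants: 2
Product: 3, (3Z,8Z)-3-methylcyclodeca-3,8-diene-1,6-dione
Conditions: O3 (1.0 equiv), CH2Cl2/MeOH, cat. pyridine, −78 °C; then Me2S
Reagents that add atoms: ozone, [O-][O+]=O
Why: Ozonolysis cleaves the most electron-rich (tetrasubstituted, ring-fusion) alkene first, opening the bicycle to the ten-membered ring whose carbonyls become C3 and C8 and whose two Z-alkenes become C1=C10 and C5=C6; no stereocentre.

**Step 3**
Reactants: 3
Product: 4, (1S,5Z,8R)-8-methoxy-1-methyl-11-oxabicyclo[6.2.1]undec-5-en-3-one (target numbering: 3-OMe-3,10-epoxy, 3R,10S, 5Z-ene, 8-one)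
Conditions: confined chiral Brønsted acid (IDPi type, 5 mol%), MeOH (2 equiv), CHCl3, −20 °C
Reagents that add atoms: methanol, CO
Why: Proposed new method: the acid protonates the trisubstituted C1=C10 alkene at C1, the developing tertiary C10 cation is captured transannularly by the C3 carbonyl oxygen (the only five-membered option; C8=O would give an oxetane), and MeOH adds to the bridged oxocarbenium ion on the face that keeps the bridge cis, with the chiral counter-anion choosing the C10 face (10S, hence 3R); closest known reactions are IDPi-catalysed asymmetric intramolecular hydroalkoxylation of unactivated alkenes and acid cyclisation of γ,δ-unsaturated ketones to 2-alkoxytetrahydrofurans.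

**Step 4**
Reactants: 4; 5, RAMP [(R)-1-amino-2-(methoxymethyl)pyrrolidine]
Product: 6, RAMP hydrazone of 4 at C8
Conditions: RAMP (1.3 equiv), 4 Å MS, cyclohexane, 60 °C
Reagents that add atoms: 5, RAMP, COC[C@H]1CCCN1N
Why: Hydrazone condensation at the only ketone installs the Enders auxiliary.

**Step 5**
Reactants: 6; 7, 2-bromo-N,N-dimethylacetamide
Product: 8, hydrazone 6 carrying CH2CONMe2 at C7
Conditions: LDA, THF, 0 °C; then 7, −100 → −78 °C
Reagents that add atoms: 7, CN(C)C(=O)CBr
Why: Enders RAMP-hydrazone alkylation: LDA removes the allylic C7–H (C9 is neopentyl-like), and the auxiliary-controlled azaenolate is alkylated on the face set by RAMP, fixing C7 in the natural sense independently of the ring.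

**Step 6**
Reactants: 8
Product: 9, C7-(dimethylcarbamoylmethyl) ketone (C7 natural configuration; 7S by CIP in this intermediate)
Conditions: CuCl2, THF / pH 7 phosphate buffer, rt
Reagents that add atoms: water, O
Why: Neutral hydrolytic hydrazone cleavage returns the ketone without epimerising C7, moving the β,γ-alkene or opening the ketal.

**Step 7**
Reactants: 9
Product: 10, C8 alcohol (8R, cis to the C7 side chain)
Conditions: L-Selectride, THF, −78 °C
Reagents that add atoms: none
Why: Ketone reduction with a bulky hydride that attacks anti to the C7 side chain (Felkin-type 1,2-induction), expected to give the 7,8-cis alcohol.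

**Step 8**
Reactants: 10; 11, angelic acid
Product: 12, C8 angelate
Conditions: 11, 2,4,6-trichlorobenzoyl chloride, Et3N, toluene; then 10, 80 °C (no DMAP)
Reagents that add atoms: 11, C/C=C(/C)C(=O)O
Why: Yamaguchi-type mixed-anhydride esterification under conditions that keep the angelate Z; C8 is retained.

**Step 9**
Reactants: 12
Product: 13, iodolactone (C6–O lactone, C5–I; 6,7-trans; 5S)
Conditions: I2, THF/H2O, rt, dark
Reagents that add atoms: iodine, II; water, O
Why: Iodolactonisation of the γ,δ-unsaturated tertiary amide (5-exo O-attack, iminium ether hydrolysed, Me2NH lost); A(1,3) strain of the Z-alkene makes C7–H eclipse the alkene so oxygen adds to C6 anti to C8 (trans lactone, natural C6), and anti addition puts iodine on C5.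

**Step 10**
Reactants: 13
Product: 14, 4Z-alkene lactone (3-OMe ketal, saturated lactone)
Conditions: DBU, toluene, 70 °C
Reagents that add atoms: none
Why: E2 dehydroiodination removes a C4–H (elimination towards C6 would give an enol lactone), and the alkene is Z because E is too strained in the nine-membered oxacycle.

**Step 11**
Reactants: 14
Product: 15, Mannich-base hemiketal (13-dimethylamino-11,13-dihydro-15-nor-niveusin B)
Conditions: LiHMDS, THF, −78 °C; CH2=NMe2+ I−; then 1 M HCl/THF work-up, NaHCO3
Reagents that add atoms: Eschenmoser's salt, C=[N+](C)C.[I-]; water, O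
Why: Lactone-enolate Mannich reaction (first half of the Eschenmoser methylenation) leaves the methylene masked as the amine, and the acidic work-up hydrolyses the now-allylic methyl ketal to the bridged hemiketal (C3 stays R because the bridge must be cis).

**Step 12**
Reactants: 15; 16, formaldehyde
Product: 17, 13-dimethylamino-11,13-dihydroniveusin B
Conditions: 37% aq. HCHO, DABCO, THF/H2O, rt
Reagents that add atoms: 16, C=O
Why: Morita–Baylis–Hillman α-hydroxymethylation of the enone tautomer of the hemiketal puts C15 on C4; the addition–elimination at C5 leaves the thermodynamic 4Z-alkene, the only geometry that lets the 3,10-hemiketal re-close.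

**Step 13**
Reactants: 17
Product: 18, niveusin B
Conditions: MeI, MeOH/CH2Cl2, rt; then aq. NaHCO3
Reagents that add atoms: none
Why: N-methylation and E1cB loss of trimethylamine (second half of the Eschenmoser methylenation) reveal the α-methylene lactone under conditions that leave the free hydroxyls and the angelate untouched.

## Compound list

1 | 2-methylnaphthalene | Cc1ccc2ccccc2c1 | starting material
2 | 2-methyl-1,4,5,8-tetrahydronaphthalene | CC1=CCC2=C(C1)CC=CC2 | intermediate
3 | (3Z,8Z)-3-methylcyclodeca-3,8-diene-1,6-dione | C/C1=C/CC(=O)C/C=C\CC(=O)C1 | intermediate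
4 | (1S,5Z,8R)-8-methoxy-1-methyl-11-oxabicyclo[6.2.1]undec-5-en-3-one | CO[C@@]12CC[C@@](C)(CC(=O)C/C=C\C1)O2 | intermediate
5 | RAMP, (R)-1-amino-2-(methoxymethyl)pyrrolidine | COC[C@H]1CCCN1N | starting material (auxiliary)
6 | RAMP hydrazone of 4 | CO[C@@]12CC[C@@](C)(CC(=NN3CCC[C@@H]3COC)C/C=C\C1)O2 | intermediate
7 | 2-bromo-N,N-dimethylacetamide | CN(C)C(=O)CBr | starting material
8 | C7-alkylated RAMP hydrazone | CO[C@@]12CC[C@@](C)(CC(=NN3CCC[C@@H]3COC)[C@@H](CC(=O)N(C)C)/C=C\C1)O2 | intermediate
9 | C7-(dimethylcarbamoylmethyl) keto-ketal | CO[C@@]12CC[C@@](C)(CC(=O)[C@@H](CC(=O)N(C)C)/C=C\C1)O2 | intermediate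
10 | C8 alcohol of 9 | CO[C@@]12CC[C@@](C)(C[C@@H](O)[C@@H](CC(=O)N(C)C)/C=C\C1)O2 | intermediate
11 | angelic acid, (Z)-2-methylbut-2-enoic acid | C/C=C(/C)C(=O)O | starting material
12 | C8 angelate of 10 | CO[C@@]12CC[C@@](C)(C[C@@H](OC(=O)/C(C)=C\C)[C@@H](CC(=O)N(C)C)/C=C\C1)O2 | intermediate
13 | 5-iodo-6,12-lactone (3-OMe ketal) | C1C(=O)O[C@@H]2[C@@H](I)C[C@@]3(OC)CC[C@@](C)(C[C@@H](OC(=O)/C(C)=C\C)[C@@H]12)O3 | intermediate
14 | 4Z-ene 6,12-lactone (3-OMe ketal) | C1C(=O)O[C@@H]2/C=C\[C@@]3(OC)CC[C@@](C)(C[C@@H](OC(=O)/C(C)=C\C)[C@@H]12)O3 | intermediate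
15 | 13-dimethylamino-11,13-dihydro-15-nor-niveusin B (C11 epimers) | CN(C)CC1C(=O)O[C@@H]2/C=C\[C@@]3(O)CC[C@@](C)(C[C@@H](OC(=O)/C(C)=C\C)[C@@H]12)O3 | intermediate
16 | formaldehyde | C=O | starting material
17 | 13-dimethylamino-11,13-dihydroniveusin B (C11 epimers) | CN(C)CC1C(=O)O[C@@H]2/C=C(/CO)[C@@]3(O)CC[C@@](C)(C[C@@H](OC(=O)/C(C)=C\C)[C@@H]12)O3 | intermediate
18 | niveusin B | C=C1C(=O)O[C@@H]2/C=C(/CO)[C@@]3(O)CC[C@@](C)(C[C@@H](OC(=O)/C(C)=C\C)[C@@H]12)O3 | target

## Summary

Total steps: 13. Longest linear sequence: 13 (fully linear from 2-methylnaphthalene).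

Steps most likely to fail, each with a fallback:

1. **Step 3 (asymmetric transannular ketalisation).** The dienedione may instead undergo transannular aldol or alkene migration, or the ee may be low. Fallback: run the cyclisation racemically (CSA, MeOH) and obtain one enantiomer by separating the diastereomeric RAMP hydrazones 6, i.e. auxiliary-based resolution instead of asymmetric catalysis.
2. **Step 7 (C8 configuration).** Facial selectivity on the medium-ring ketone is not secure. Fallback: if the 8-epi alcohol predominates, carry it forward and form the ester with inversion (Mitsunobu with angelic acid, PPh3, DIAD) instead of retentive acylation.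
3. **Step 12 (MBH on a hindered enone masked as its hemiketal).** The conjugate addition at C5 may be too slow. Fallback: change the source of C15 by starting from 1,6-dimethylnaphthalene so that C15 is carried as the C4 methyl; dehydroiodination then goes by E1cB through the C3 ketone, and the last step becomes SeO2/t-BuOOH allylic hydroxylation. A shorter detour is α-iodination of the enone (I2, pyridine) followed by Stille coupling with Bu3SnCH2OH.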